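- Monday's run and Tuesday's run differ in the nucleophile charge, 0.900 against 2.00 equivalents, and we must say what north, south-west and west have done when they stop.

| setting | Monday's | Tuesday's | north | south-west | west |
|---|---|---|---|---|---|
| electrophile | 20 mM | 20 mM | 20 mM | 20 mM | 20 mM |
| nucleophile | 18 mM | 40 mM | 26.0 mM | 39.0 mM | 58.0 mM |
| gas | 4.5 mM (held) | 4.5 mM (held) | 4.5 mM (held) | 4.5 mM (held) | 4.5 mM (held) |
| remark | run made earlier | run made earlier |  |  |  |
| time |  |  | 40 min | 40 min | 40 min |

- Monday's (time / min: electrophile / %, product / %): 5.00: 75, 15; 10.0: 61, 23; 15.0: 48, 27; 20.0: 42, 29; 25.0: 35, 32; 30.0: 34, 35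
- Tuesday's (time / min: electrophile / %, product / %): 2.50: 78, 17; 4.00: 65, 26; 6.00: 56, 33; 10.0: 41, 46; 15.0: 28, 53; 30.0: 12, 66

(readings scatter by 1.5 percentage points)

- the numbers in the tables scatter with a standard deviation of 1.5 percentage points
- at the start none of the gas is in solution
- what has gone from electrophile into another species counts as reacted, even if it can come back

* part of the electrophile that has reacted at the end, north
* part of the electrophile that has reacted at the end, south-west
* part of the electrophile that has reacted at the end, west
* what raising the concentration of nucleophile from its lowest to its highest value here does to the part of the electrophile that has reacted (changes below 5 percentage points count as none) (no change / it falls / it rises)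

- At 10.0 min the runs seem to disagree: Tuesday's run holds twice Monday's product, 46 % against 23 %, yet it has consumed 59.0 % of its electrophile against 39.0 %, a ratio of 1.51.
- In Monday's readings at 10.0 min product is the larger channel, so we take it as the main one and reckon just the correction, the gap: the part of the charge that is neither electrophile nor product. That reading is 16.0 % on Monday and 13.0 % on Tuesday, a difference of 3 percentage points against a scatter of 1.5 points per reading, so the gap reads no larger on Tuesday although the nucleophile charge is larger, and this clears up the disagreement.
- Product per unit of gap, divided by equivalents of nucleophile, reads 1.60 on Monday and 1.77 on Tuesday, each carrying the scatter of its readings.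
- Their mean, 1.68, is our split per equivalent, a selectivity factor between product and gap.
- Read at 10.0 min, it is carried unchanged to the stop as our assumption; multiplied by the equivalents charged, it gives our own estimate of 2.19 parts product per part gap in north and 4.88 in west. This estimate describes what the reacted part consists of, not its size.
- The forecast gives 84 % for north, 93 % for south-west and 97 % for west, and on the trend it rises: “More nucleophile therefore raises conversion”.
- North, south-west and west give 81.3 %, 89.9 % and 96.2 %. Across the range of nucleophile, it rises by 15 points, so the forecast stands within its tolerance.

    electrophile + nucleophile → acid set free + product (k = 0.0380 M⁻¹ s⁻¹)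
    nucleophile + acid set free ⇌ protonated nucleophile, settled at all times (K = 1.20 × 10⁵ M⁻¹)
    acid set free + free base ⇌ salt of the base (K = 1.20 × 10⁵ M⁻¹, k = 2.60 M⁻¹ s⁻¹)
    electrophile ⇌ dormant form (K = 2.40, k = 4.10 × 10⁻⁴ s⁻¹)
    gas ⇌ free base, rate k5*(csat - [free base]) (kL = 0.00560 s⁻¹)

- The gap is the dormant form, and the reacted part in north is 50.4 % product and 31.0 % dormant form at 40.0 min, a ratio of 1.63, below our 2.19. At 6.85 min in north, the electrophile's half-life is 19 min by the product path against 28 min by the forward path to dormant form, so the product path uses electrophile 1.5 times as fast, while west at 40.0 min holds 80.2 % product and 16.0 % dormant form, a ratio of 5.01 against our 4.88.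

The runs were generated by integration with constants of no real substance.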